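## Retrosynthetic overview

1. The last step is hydrogenolysis of twelve benzyl ethers. Before it, the pyran ring of the bottom flavan-3,4-diol unit is cut at O1–C8a and C4a–C4: an aryne across C4a≡C8a of its ring A (already joined through C8 to C4 of the middle unit) plus a syn-aldol aldehyde that supplies O1, C2, C3 and C4.
2. Enabling feature: in every unit the pyran ring is fused to the phloroglucinol ring A through the adjacent carbons C8a (oxygen-bearing) and C4a (carbon-bearing), and the C5 oxygen sits next to C4a. It polarises the aryne so that O1 adds at C8a and the carbanion appears at C4a, 1,5 to the formyl carbon C4. The acid-labile benzylic C4–OH of the bottom unit is thus made last and never meets acid.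
3. The same annulation builds the top and middle units earlier. Each chroman-4-ol is oxidised to the 4-ketone, a metalated symmetric dibromophloroglucinol "cap" is added (as the aryllithium to the top-unit ketone, as the arylmagnesium chloride to the dimer ketone), and ionic hydride reduction sets the all-cis C4 (hydride anti to the axial 3-OBn). The cap is then converted into the next ortho-silylaryl triflate.
4. C2 and C3 of every unit come from Evans syn-glycolate aldols with 4-(benzyloxy)benzaldehyde: (R)-auxiliary for the top and bottom units, (S)-auxiliary for the middle unit.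
5. Ring order: pyran ring of the top unit (step 13), of the middle unit (step 19), of the bottom unit (step 25).

Key step: step 25

Assumption: both enantiomers of the N-(benzyloxyacetyl)-4-benzyloxazolidinone are bought; otherwise each needs one N-acylation with benzyloxyacetyl chloride.
Remark: the C4 configuration of the two chroman-4-ols that are oxidised to ketones is of no consequence; their SMILES show the expected 3,4-trans isomer.

## Route

Step 1
Reactants: 1 (R)-4-benzyl-3-[(benzyloxy)acetyl]oxazolidin-2-one; 2 4-(benzyloxy)benzaldehyde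
Product: 4 (R)-4-benzyl-3-[(2R,3S)-2-(benzyloxy)-3-[4-(benzyloxy)phenyl]-3-hydroxypropanoyl]oxazolidin-2-one, via Z-boron enolate 3 (not isolated)
Conditions: Bu2BOTf, Et3N, CH2Cl2, −78 → 0 °C; then 2, −78 → 0 °C; pH 7 buffer, MeOH, H2O2
Reagents that add atoms: none
Why: Evans syn-aldol: the Z-boron enolate reacts through a closed chair transition state on the face left open by the (R)-benzyl group, which should set both centres (2R,3S) and leave the benzylic hydroxyl free next to the benzylated glycolate oxygen.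

Step 2
Reactants: 4 syn-aldol imide
Product: 5 (2R,3S)-2-(benzyloxy)-3-[4-(benzyloxy)phenyl]-3-hydroxy-N-methoxy-N-methylpropanamide
Conditions: MeNHOMe·HCl, AlMe3, CH2Cl2, −10 → 0 °C; aq. potassium sodium tartrate
Reagents that add atoms: N,O-dimethylhydroxylamine hydrochloride, CNOC.Cl
Why: Weinreb transamidation with the aluminium amide, assisted by the free β-hydroxyl, cleaves the auxiliary at the exocyclic carbonyl without touching either stereocentre.

Step 3
Reactants: 5 hydroxy Weinreb amide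
Product: 6 (2R,3S)-2-(benzyloxy)-3-[4-(benzyloxy)phenyl]-N-methoxy-N-methyl-3-[(trimethylsilyl)oxy]propanamide
Conditions: Me3SiCl, imidazole, CH2Cl2, 0 °C
Reagents that add atoms: chlorotrimethylsilane, C[Si](C)(C)Cl
Why: Silyl ether formation turns the benzylic hydroxyl into a fluoride-labile trimethylsilyl ether, the proton-free alkoxide source needed for the annulation.

Step 4
Reactants: 6 silylated Weinreb amide
Product: 7 (2R,3S)-2-(benzyloxy)-3-[4-(benzyloxy)phenyl]-3-[(trimethylsilyl)oxy]propanal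
Conditions: i-Bu2AlH, THF, −78 °C; aq. potassium sodium tartrate, 0 °C
Reagents that add atoms: none
Why: Weinreb amide reduction stops at the chelated aluminium hemiaminal, so hydrolysis should give the α-benzyloxy aldehyde without over-reduction, and −78 °C with neutral work-up keeps the α-centre and the silyl ether.

Step 5
Reactants: 8 (S)-4-benzyl-3-[(benzyloxy)acetyl]oxazolidin-2-one; 2 4-(benzyloxy)benzaldehyde
Product: 10 (S)-4-benzyl-3-[(2S,3R)-2-(benzyloxy)-3-[4-(benzyloxy)phenyl]-3-hydroxypropanoyl]oxazolidin-2-one, via Z-boron enolate 9 (not isolated)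
Conditions: Bu2BOTf, Et3N, CH2Cl2, −78 → 0 °C; then 2, −78 → 0 °C; pH 7 buffer, MeOH, H2O2
Reagents that add atoms: none
Why: Evans syn-aldol as in step 1 with the enantiomeric auxiliary, which should set the mirror-image centres (2S,3R).

Step 6
Reactants: 10 syn-aldol imide
Product: 11 (2S,3R)-2-(benzyloxy)-3-[4-(benzyloxy)phenyl]-3-hydroxy-N-methoxy-N-methylpropanamide
Conditions: MeNHOMe·HCl, AlMe3, CH2Cl2, −10 → 0 °C; aq. potassium sodium tartrate
Reagents that add atoms: N,O-dimethylhydroxylamine hydrochloride, CNOC.Cl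
Why: Weinreb transamidation as in step 2, with no change at the stereocentres.

Step 7
Reactants: 11 hydroxy Weinreb amide
Product: 12 (2S,3R)-2-(benzyloxy)-3-[4-(benzyloxy)phenyl]-N-methoxy-N-methyl-3-[(trimethylsilyl)oxy]propanamide
Conditions: Me3SiCl, imidazole, CH2Cl2, 0 °C
Reagents that add atoms: chlorotrimethylsilane, C[Si](C)(C)Cl
Why: Silyl ether formation as in step 3.

Step 8
Reactants: 12 silylated Weinreb amide
Product: 13 (2S,3R)-2-(benzyloxy)-3-[4-(benzyloxy)phenyl]-3-[(trimethylsilyl)oxy]propanal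
Conditions: i-Bu2AlH, THF, −78 °C; aq. potassium sodium tartrate, 0 °C
Reagents that add atoms: none
Why: Weinreb amide reduction as in step 4.

Step 9
Reactants: 14 3,5-bis(benzyloxy)phenol
Product: 15 3,5-bis(benzyloxy)-2-bromophenol
Conditions: NBS (1.0 equiv), CH2Cl2, −78 °C
Reagents that add atoms: N-bromosuccinimide, O=C1CCC(=O)N1Br
Why: Electrophilic aromatic bromination with NBS at low temperature should go ortho to the free hydroxyl of a 3,5-dialkoxyphenol through hydrogen-bonded delivery of bromine.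

Step 10
Reactants: 15 3,5-bis(benzyloxy)-2-bromophenol
Product: 18 3,5-bis(benzyloxy)-2-(trimethylsilyl)phenyl trifluoromethanesulfonate, via aryl trimethylsilyl ether 16 (not isolated), via lithium silylphenoxide 17 (not isolated)
Conditions: (Me3Si)2NH, THF, 65 °C, evaporate; n-BuLi, THF, −78 °C; then Tf2O, −78 °C
Reagents that add atoms: hexamethyldisilazane, C[Si](C)(C)N[Si](C)(C)C; trifluoromethanesulfonic anhydride, O=S(=O)(OS(=O)(=O)C(F)(F)F)C(F)(F)F
Why: O-silylation, bromine–lithium exchange, anionic 1,3 O-to-C silyl shift (retro-Brook rearrangement) and O-triflation form the standard sequence to an ortho-silylaryl triflate and place the silyl group between the triflate carbon and a benzyloxy carbon.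

Step 11
Reactants: 14 3,5-bis(benzyloxy)phenol
Product: 19 3,5-bis(benzyloxy)-2,6-dibromophenol
Conditions: NBS (2.1 equiv), i-Pr2NH (cat.), CH2Cl2, −78 → 0 °C
Reagents that add atoms: N-bromosuccinimide, O=C1CCC(=O)N1Br
Why: Amine-catalysed NBS bromination of phenols is ortho-selective, so two equivalents should give the symmetric 2,6-dibromide in which both bromines are equivalent.

Step 12
Reactants: 19 3,5-bis(benzyloxy)-2,6-dibromophenol
Product: 20 2-(allyloxy)-4,6-bis(benzyloxy)-1,3-dibromobenzene (the cap)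
Conditions: allyl bromide, K2CO3, DMF, rt
Reagents that add atoms: allyl bromide, C=CCBr
Why: Williamson etherification of the phenoxide; the allyl ether withstands organolithium and organomagnesium reagents and acid and is removed later under neutral conditions.

Step 13
Reactants: 18 ortho-silylaryl triflate; 7 (2R,3S)-aldehyde
Product: 22 (2S,3S,4R)-3,5,7-tris(benzyloxy)-2-[4-(benzyloxy)phenyl]chroman-4-ol, via aryne 21 (not isolated)
Conditions: CsF, 18-crown-6, THF, rt, slow addition of 7; aq. NaHCO3 work-up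
Reagents that add atoms: none
Why: Proposed new method: fluoride releases 3,5-bis(benzyloxy)benzyne and unmasks the benzylic oxygen of 7 as a proton-free alkoxide, which adds to the aryne carbon remote from the 3-benzyloxy group, and the aryl anion next to that benzyloxy group closes onto the formyl carbon (6-exo-trig); the closest known reaction type is the fluoride-induced aryne annulation of salicylaldehydes to xanthen-9-ols, extended here from a phenoxide to a silyl-masked aliphatic alkoxide; C2 and C3 come unchanged from the aldol and the C4 configuration is irrelevant here.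

Step 14
Reactants: 22 top-unit chroman-4-ol
Product: 23 (2S,3R)-3,5,7-tris(benzyloxy)-2-[4-(benzyloxy)phenyl]chroman-4-one (2,3-cis)
Conditions: Dess–Martin periodinane, pyridine, CH2Cl2, 0 °C → rt
Reagents that add atoms: none
Why: Dess–Martin oxidation of the benzylic alcohol under buffered conditions should give the 2,3-cis chroman-4-one without epimerising the α-benzyloxy centre, and it erases the C4 centre.

Step 15
Reactants: 20 cap; 23 top-unit ketone
Product: 25 top-unit tertiary carbinol carrying the 2-(allyloxy)-4,6-bis(benzyloxy)-3-bromophenyl group at C4, via aryllithium 24 (not isolated)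
Conditions: n-BuLi (1.0 equiv), THF, −78 °C; then 23, −78 °C; H2O
Reagents that add atoms: none
Why: Bromine–lithium exchange on the symmetric dibromide gives the same aryllithium whichever bromine reacts, and its 1,2-addition to the ketone at −78 °C joins ring A of the future middle unit to C4 of the top unit; the carbinol configuration is lost in the next step.

Step 16
Reactants: 25 top-unit carbinol
Product: 26 all-cis top unit carrying the allyl-protected bromo cap at C4
Conditions: Bu3SnH, CF3CO2H, CH2Cl2, 0 °C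
Reagents that add atoms: none
Why: Ionic hydrogenation: acid ionises the doubly benzylic tertiary alcohol and the tin hydride attacks the cation axially, anti to the pseudo-axial 3-benzyloxy group, so the aryl group should end cis to 3-OBn and to the 2-aryl group (all-cis), the outcome known for 2,3-cis 4-aryl-4-hydroxyflavans.

Step 17
Reactants: 26 allyl ether
Product: 27 all-cis top unit carrying the 4,6-bis(benzyloxy)-3-bromo-2-hydroxyphenyl group at C4
Conditions: Pd(PPh3)4 (cat.), morpholine, THF, rt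
Reagents that add atoms: none
Why: Tsuji–Trost deallylation (π-allyl complex of palladium trapped by morpholine) frees the phenol under neutral conditions that spare benzyl ethers and the hindered aryl bromide.

Step 18
Reactants: 27 bromophenol
Product: 30 top unit carrying the ortho-silylaryl triflate, via aryl trimethylsilyl ether 28 (not isolated), via lithium silylphenoxide 29 (not isolated)
Conditions: (Me3Si)2NH, THF, 65 °C, evaporate; n-BuLi, THF, −78 °C; then Tf2O, −78 °C
Reagents that add atoms: hexamethyldisilazane, C[Si](C)(C)N[Si](C)(C)C; trifluoromethanesulfonic anhydride, O=S(=O)(OS(=O)(=O)C(F)(F)F)C(F)(F)F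
Why: Retro-Brook sequence as in step 10: the only bromine in the molecule is exchanged, the silyl group moves from oxygen to the ortho carbon and the phenoxide is triflated.

Step 19
Reactants: 30 top unit with ortho-silylaryl triflate; 13 (2S,3R)-aldehyde
Product: 32 top–middle dimer with a free 4-hydroxyl on the middle unit, via aryne 31 (not isolated)
Conditions: CsF, 18-crown-6, THF, rt, slow addition of 13; aq. NaHCO3 work-up
Reagents that add atoms: none
Why: Proposed new method: same fluoride-triggered annulation as in step 13 (silyl-masked alkoxide adds to the aryne, the aryl anion closes 6-exo-trig onto the formyl group; closest known reaction type: aryne annulation of salicylaldehydes to xanthen-9-ols), with the adjacent benzyloxy group directing oxygen to the aryne carbon next to the top-unit substituent so that the new pyran ring is fused in the 4→8 sense; C2 and C3 (2R,3R) come from the aldol and the C4 configuration is irrelevant.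

Step 20
Reactants: 32 dimer 4-ol
Product: 33 top–middle dimer 4-ketone (middle unit 2R,3S, 2,3-cis)
Conditions: Dess–Martin periodinane, pyridine, CH2Cl2, 0 °C → rt
Reagents that add atoms: none
Why: Dess–Martin oxidation as in step 14, with no epimerisation of the 2,3-cis α-benzyloxy ketone expected.

Step 21
Reactants: 20 cap; 33 dimer ketone
Product: 35 dimer tertiary carbinol carrying the cap at C4 of the middle unit, via arylmagnesium chloride 34 (not isolated)
Conditions: i-PrMgCl·LiCl (1.05 equiv), THF, −15 → 0 °C; then 33, −40 → 0 °C; H2O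
Reagents that add atoms: none
Why: Bromine–magnesium exchange with the turbo-Grignard reagent on the symmetric dibromide, helped by the two ether oxygens that flank each bromine and by the inductive pull of the second bromine, gives the same arylmagnesium chloride whichever bromine reacts, and its chelation-assisted Grignard 1,2-addition to the α-benzyloxy ketone joins ring A of the future bottom unit to C4 of the middle unit while the lower basicity of the magnesium reagent limits enolisation toward the epimerisable C3 of the dimer ketone; the carbinol configuration is lost in the next step.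

Step 22
Reactants: 35 dimer carbinol
Product: 36 dimer with all-cis middle unit carrying the allyl-protected bromo cap at C4
Conditions: Bu3SnH, CF3CO2H, CH2Cl2, 0 °C
Reagents that add atoms: none
Why: Ionic hydrogenation as in step 16: hydride attacks anti to the pseudo-axial 3-benzyloxy group of the middle unit, which should set its all-cis C4, and the short cold acid exposure should leave the existing interflavan bond intact.

Step 23
Reactants: 36 allyl ether
Product: 37 dimer carrying the 4,6-bis(benzyloxy)-3-bromo-2-hydroxyphenyl group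
Conditions: Pd(PPh3)4 (cat.), morpholine, THF, rt
Reagents that add atoms: none
Why: Tsuji–Trost deallylation as in step 17.

Step 24
Reactants: 37 bromophenol
Product: 40 dimer carrying the ortho-silylaryl triflate, via aryl trimethylsilyl ether 38 (not isolated), via lithium silylphenoxide 39 (not isolated)
Conditions: (Me3Si)2NH, THF, 65 °C, evaporate; n-BuLi, THF, −78 °C; then Tf2O, −78 °C
Reagents that add atoms: hexamethyldisilazane, C[Si](C)(C)N[Si](C)(C)C; trifluoromethanesulfonic anhydride, O=S(=O)(OS(=O)(=O)C(F)(F)F)C(F)(F)F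
Why: Retro-Brook sequence as in steps 10 and 18.

Step 25
Reactants: 40 dimer with ortho-silylaryl triflate; 7 (2R,3S)-aldehyde
Product: 42 dodeca-O-benzyl trimer with free 4-hydroxyl on the bottom unit, via aryne 41 (not isolated)
Conditions: CsF, 18-crown-6, THF, 0 °C → rt, slow addition of 7; aq. NaHCO3 work-up
Reagents that add atoms: none
Why: Proposed new method: fluoride strips the silyl group of 40 to release aryne 41 and at the same time unmasks the benzylic oxygen of 7 as a proton-free caesium alkoxide; this alkoxide adds to the aryne carbon remote from the 5-benzyloxy group (O1–C8a), and the aryl anion left at C4a, stabilised by the neighbouring C5 oxygen, sits 1,5 to the formyl carbon and closes the pyran ring by 6-exo-trig addition (C4a–C4). The closest known reaction type is the fluoride-induced annulation of arynes with salicylaldehydes (phenoxide addition, then capture of the aryl anion by the formyl group to give xanthen-9-ols); the extension is an aliphatic benzylic alkoxide delivered from its trimethylsilyl ether, so that no O–H proton can quench the aryl anion. Regiochemistry (oxygen at C8a, carbon at C4a, hence the 4→8 fusion) follows from the inductive polarisation of 3-alkoxyarynes, here by the C5 benzyloxy group beside C4a. C2 and C3 arrive intact from the aldol fragment (2S,3S in the product); C4 should form 3,4-trans (4R) because the formyl C=O lies anti to the axial C3–OBn dipole in the closing ring (Cornforth arrangement, no chelation with crown-complexed caesium), which also keeps the new C4 oxygen pseudo-axial and away from the peri 5-benzyloxy group. The step needs the aryl anion to be captured by the aldehyde rather than by a proton, and the β-alkoxy aldehyde to survive retro-aldol cleavage; aprotic THF, release of the alkoxide only in the presence of the aryne (slow addition) and low temperature should secure this. Because the benzylic C4–OH is created here, after all acid steps, it is never exposed to ionising conditions.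

Step 26
Reactants: 42 dodeca-O-benzyl trimer
Product: 43 target trimer (CNP0159291.1)
Conditions: H2 (1 atm), Pd(OH)2/C, THF/MeOH, rt
Reagents that add atoms: none
Why: Catalytic hydrogenolysis of the twelve benzyl ethers in neutral medium, where the benzylic C4–OH and the pyran C2–O bonds should cleave much more slowly than benzyl ethers; no stereocentre is touched.

## Compound list

1 | (R)-4-benzyl-3-[(benzyloxy)acetyl]oxazolidin-2-one | O=C(COCc1ccccc1)N1[C@H](Cc2ccccc2)COC1=O | starting material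
2 | 4-(benzyloxy)benzaldehyde | O=Cc1ccc(OCc2ccccc2)cc1 | starting material
3 | Z-dibutylboron enolate of 1 (not isolated) | CCCCB(CCCC)O/C(=C\OCc1ccccc1)N1[C@H](Cc2ccccc2)COC1=O | intermediate
4 | (R)-4-benzyl-3-[(2R,3S)-2-(benzyloxy)-3-[4-(benzyloxy)phenyl]-3-hydroxypropanoyl]oxazolidin-2-one | O=C([C@H](OCc1ccccc1)[C@@H](O)c1ccc(OCc2ccccc2)cc1)N1[C@H](Cc2ccccc2)COC1=O | intermediate
5 | (2R,3S)-2-(benzyloxy)-3-[4-(benzyloxy)phenyl]-3-hydroxy-N-methoxy-N-methylpropanamide | CON(C)C(=O)[C@H](OCc1ccccc1)[C@@H](O)c1ccc(OCc2ccccc2)cc1 | intermediate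
6 | (2R,3S)-2-(benzyloxy)-3-[4-(benzyloxy)phenyl]-N-methoxy-N-methyl-3-[(trimethylsilyl)oxy]propanamide | CON(C)C(=O)[C@H](OCc1ccccc1)[C@@H](O[Si](C)(C)C)c1ccc(OCc2ccccc2)cc1 | intermediate
7 | (2R,3S)-2-(benzyloxy)-3-[4-(benzyloxy)phenyl]-3-[(trimethylsilyl)oxy]propanal | O=C[C@H](OCc1ccccc1)[C@@H](O[Si](C)(C)C)c1ccc(OCc2ccccc2)cc1 | intermediate
8 | (S)-4-benzyl-3-[(benzyloxy)acetyl]oxazolidin-2-one | O=C(COCc1ccccc1)N1[C@@H](Cc2ccccc2)COC1=O | starting material
9 | Z-dibutylboron enolate of 8 (not isolated) | CCCCB(CCCC)O/C(=C\OCc1ccccc1)N1[C@@H](Cc2ccccc2)COC1=O | intermediate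
10 | (S)-4-benzyl-3-[(2S,3R)-2-(benzyloxy)-3-[4-(benzyloxy)phenyl]-3-hydroxypropanoyl]oxazolidin-2-one | O=C([C@@H](OCc1ccccc1)[C@H](O)c1ccc(OCc2ccccc2)cc1)N1[C@@H](Cc2ccccc2)COC1=O | intermediate
11 | (2S,3R)-2-(benzyloxy)-3-[4-(benzyloxy)phenyl]-3-hydroxy-N-methoxy-N-methylpropanamide | CON(C)C(=O)[C@@H](OCc1ccccc1)[C@H](O)c1ccc(OCc2ccccc2)cc1 | intermediate
12 | (2S,3R)-2-(benzyloxy)-3-[4-(benzyloxy)phenyl]-N-methoxy-N-methyl-3-[(trimethylsilyl)oxy]propanamide | CON(C)C(=O)[C@@H](OCc1ccccc1)[C@H](O[Si](C)(C)C)c1ccc(OCc2ccccc2)cc1 | intermediate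
13 | (2S,3R)-2-(benzyloxy)-3-[4-(benzyloxy)phenyl]-3-[(trimethylsilyl)oxy]propanal | O=C[C@@H](OCc1ccccc1)[C@H](O[Si](C)(C)C)c1ccc(OCc2ccccc2)cc1 | intermediate
14 | 3,5-bis(benzyloxy)phenol | Oc1cc(OCc2ccccc2)cc(OCc2ccccc2)c1 | starting material
15 | 3,5-bis(benzyloxy)-2-bromophenol | Oc1cc(OCc2ccccc2)cc(OCc2ccccc2)c1Br | intermediate
16 | [3,5-bis(benzyloxy)-2-bromophenoxy]trimethylsilane (not isolated) | C[Si](C)(C)Oc1cc(OCc2ccccc2)cc(OCc2ccccc2)c1Br | intermediate
17 | lithium 3,5-bis(benzyloxy)-2-(trimethylsilyl)phenoxide (not isolated) | [Li+].[O-]c1cc(OCc2ccccc2)cc(OCc2ccccc2)c1[Si](C)(C)C | intermediate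
18 | 3,5-bis(benzyloxy)-2-(trimethylsilyl)phenyl trifluoromethanesulfonate | C[Si](C)(C)c1c(OCc2ccccc2)cc(OCc2ccccc2)cc1OS(=O)(=O)C(F)(F)F | intermediate
19 | 3,5-bis(benzyloxy)-2,6-dibromophenol | Oc1c(Br)c(OCc2ccccc2)cc(OCc2ccccc2)c1Br | intermediate
20 | 2-(allyloxy)-4,6-bis(benzyloxy)-1,3-dibromobenzene (cap) | C=CCOc1c(Br)c(OCc2ccccc2)cc(OCc2ccccc2)c1Br | intermediate
21 | 3,5-bis(benzyloxy)benzyne (1,2-didehydro-3,5-bis(benzyloxy)benzene, not isolated) | C1#CC(OCc2ccccc2)=CC(OCc2ccccc2)=C1 | intermediate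
22 | (2S,3S,4R)-3,5,7-tris(benzyloxy)-2-[4-(benzyloxy)phenyl]chroman-4-ol (2,3-cis, 3,4-trans) | c1c(OCc5ccccc5)cc(OCc5ccccc5)c2c1O[C@@H](c1ccc(OCc5ccccc5)cc1)[C@@H](OCc5ccccc5)[C@@H]2O | intermediate
23 | (2S,3R)-3,5,7-tris(benzyloxy)-2-[4-(benzyloxy)phenyl]chroman-4-one (2,3-cis) | c1c(OCc5ccccc5)cc(OCc5ccccc5)c2c1O[C@@H](c1ccc(OCc5ccccc5)cc1)[C@@H](OCc5ccccc5)C2=O | intermediate
24 | [2-(allyloxy)-4,6-bis(benzyloxy)-3-bromophenyl]lithium (not isolated) | [Li]c1c(OCC=C)c(Br)c(OCc2ccccc2)cc1OCc1ccccc1 | intermediate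
25 | (2S,3R)-4-[2-(allyloxy)-4,6-bis(benzyloxy)-3-bromophenyl]-3,5,7-tris(benzyloxy)-2-[4-(benzyloxy)phenyl]chroman-4-ol, 4-OH cis and 4-aryl trans to 3-OBn | C=CCOc1c(Br)c(OCc5ccccc5)cc(OCc5ccccc5)c1[C@]1(O)c2c(OCc5ccccc5)cc(OCc5ccccc5)cc2O[C@@H](c2ccc(OCc5ccccc5)cc2)[C@H]1OCc5ccccc5 | intermediate
26 | (2S,3S)-4-[2-(allyloxy)-4,6-bis(benzyloxy)-3-bromophenyl]-3,5,7-tris(benzyloxy)-2-[4-(benzyloxy)phenyl]chroman, all-cis (4-aryl cis to 3-OBn and to 2-aryl) | C=CCOc1c(Br)c(OCc5ccccc5)cc(OCc5ccccc5)c1[C@H]1c2c(OCc5ccccc5)cc(OCc5ccccc5)cc2O[C@@H](c2ccc(OCc5ccccc5)cc2)[C@H]1OCc5ccccc5 | intermediate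
27 | (2S,3S)-4-[4,6-bis(benzyloxy)-3-bromo-2-hydroxyphenyl]-3,5,7-tris(benzyloxy)-2-[4-(benzyloxy)phenyl]chroman, all-cis | Oc1c(Br)c(OCc5ccccc5)cc(OCc5ccccc5)c1[C@H]1c2c(OCc5ccccc5)cc(OCc5ccccc5)cc2O[C@@H](c2ccc(OCc5ccccc5)cc2)[C@H]1OCc5ccccc5 | intermediate
28 | trimethylsilyl ether of phenol 27 (not isolated) | C[Si](C)(C)Oc1c(Br)c(OCc5ccccc5)cc(OCc5ccccc5)c1[C@H]1c2c(OCc5ccccc5)cc(OCc5ccccc5)cc2O[C@@H](c2ccc(OCc5ccccc5)cc2)[C@H]1OCc5ccccc5 | intermediate
29 | lithium phenoxide of the all-cis top unit carrying the 4,6-bis(benzyloxy)-2-oxido-3-(trimethylsilyl)phenyl group (not isolated) | [Li+].[O-]c1c([Si](C)(C)C)c(OCc5ccccc5)cc(OCc5ccccc5)c1[C@H]1c2c(OCc5ccccc5)cc(OCc5ccccc5)cc2O[C@@H](c2ccc(OCc5ccccc5)cc2)[C@H]1OCc5ccccc5 | intermediate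
30 | (2S,3S)-4-[4,6-bis(benzyloxy)-2-[(trifluoromethylsulfonyl)oxy]-3-(trimethylsilyl)phenyl]-3,5,7-tris(benzyloxy)-2-[4-(benzyloxy)phenyl]chroman, all-cis | FC(F)(F)S(=O)(=O)Oc1c([Si](C)(C)C)c(OCc5ccccc5)cc(OCc5ccccc5)c1[C@H]1c2c(OCc5ccccc5)cc(OCc5ccccc5)cc2O[C@@H](c2ccc(OCc5ccccc5)cc2)[C@H]1OCc5ccccc5 | intermediate
31 | aryne: all-cis top unit carrying the 4,6-bis(benzyloxy)-2,3-didehydrophenyl group at C4 (not isolated) | C1#CC(OCc5ccccc5)=CC(OCc5ccccc5)=C1[C@H]1c2c(OCc5ccccc5)cc(OCc5ccccc5)cc2O[C@@H](c2ccc(OCc5ccccc5)cc2)[C@H]1OCc5ccccc5 | intermediate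
32 | (2R,3R,4S)-3,5,7-tris(benzyloxy)-2-[4-(benzyloxy)phenyl]-8-[(2S,3S,4R)-3,5,7-tris(benzyloxy)-2-[4-(benzyloxy)phenyl]chroman-4-yl]chroman-4-ol (top unit all-cis) | c5ccccc5COc1ccc([C@H]2Oc3c(c(OCc5ccccc5)cc(OCc5ccccc5)c3[C@H]3c4c(OCc5ccccc5)cc(OCc5ccccc5)cc4O[C@@H](c4ccc(OCc5ccccc5)cc4)[C@H]3OCc5ccccc5)[C@H](O)[C@H]2OCc5ccccc5)cc1 | intermediate
33 | (2R,3S)-3,5,7-tris(benzyloxy)-2-[4-(benzyloxy)phenyl]-8-[(2S,3S,4R)-3,5,7-tris(benzyloxy)-2-[4-(benzyloxy)phenyl]chroman-4-yl]chroman-4-one (2,3-cis) | c5ccccc5COc1ccc([C@H]2Oc3c(c(OCc5ccccc5)cc(OCc5ccccc5)c3[C@H]3c4c(OCc5ccccc5)cc(OCc5ccccc5)cc4O[C@@H](c4ccc(OCc5ccccc5)cc4)[C@H]3OCc5ccccc5)C(=O)[C@H]2OCc5ccccc5)cc1 | intermediate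
34 | [2-(allyloxy)-4,6-bis(benzyloxy)-3-bromophenyl]magnesium chloride, as its LiCl complex (not isolated) | Cl[Mg]c1c(OCC=C)c(Br)c(OCc2ccccc2)cc1OCc1ccccc1 | intermediate
35 | dimer carbinol: 33 with C4 of the middle unit carrying OH (cis to 3-OBn) and the 2-(allyloxy)-4,6-bis(benzyloxy)-3-bromophenyl group (trans to 3-OBn) | c5ccccc5COc1ccc([C@H]2Oc3c(c(OCc5ccccc5)cc(OCc5ccccc5)c3[C@H]3c4c(OCc5ccccc5)cc(OCc5ccccc5)cc4O[C@@H](c4ccc(OCc5ccccc5)cc4)[C@H]3OCc5ccccc5)[C@](O)(c3c(OCc5ccccc5)cc(OCc5ccccc5)c(Br)c3OCC=C)[C@H]2OCc5ccccc5)cc1 | intermediate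
36 | dimer with all-cis (2R,3R) middle unit carrying the 2-(allyloxy)-4,6-bis(benzyloxy)-3-bromophenyl group at C4 | c5ccccc5COc1ccc([C@H]2Oc3c(c(OCc5ccccc5)cc(OCc5ccccc5)c3[C@H]3c4c(OCc5ccccc5)cc(OCc5ccccc5)cc4O[C@@H](c4ccc(OCc5ccccc5)cc4)[C@H]3OCc5ccccc5)[C@@H](c3c(OCc5ccccc5)cc(OCc5ccccc5)c(Br)c3OCC=C)[C@H]2OCc5ccccc5)cc1 | intermediate
37 | dimer with all-cis middle unit carrying the 4,6-bis(benzyloxy)-3-bromo-2-hydroxyphenyl group at C4 | c5ccccc5COc1ccc([C@H]2Oc3c(c(OCc5ccccc5)cc(OCc5ccccc5)c3[C@H]3c4c(OCc5ccccc5)cc(OCc5ccccc5)cc4O[C@@H](c4ccc(OCc5ccccc5)cc4)[C@H]3OCc5ccccc5)[C@@H](c3c(OCc5ccccc5)cc(OCc5ccccc5)c(Br)c3O)[C@H]2OCc5ccccc5)cc1 | intermediate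
38 | trimethylsilyl ether of phenol 37 (not isolated) | c5ccccc5COc1ccc([C@H]2Oc3c(c(OCc5ccccc5)cc(OCc5ccccc5)c3[C@H]3c4c(OCc5ccccc5)cc(OCc5ccccc5)cc4O[C@@H](c4ccc(OCc5ccccc5)cc4)[C@H]3OCc5ccccc5)[C@@H](c3c(OCc5ccccc5)cc(OCc5ccccc5)c(Br)c3O[Si](C)(C)C)[C@H]2OCc5ccccc5)cc1 | intermediate
39 | lithium phenoxide of the dimer carrying the 4,6-bis(benzyloxy)-2-oxido-3-(trimethylsilyl)phenyl group (not isolated) | c5ccccc5COc1ccc([C@H]2Oc3c(c(OCc5ccccc5)cc(OCc5ccccc5)c3[C@H]3c4c(OCc5ccccc5)cc(OCc5ccccc5)cc4O[C@@H](c4ccc(OCc5ccccc5)cc4)[C@H]3OCc5ccccc5)[C@@H](c3c(OCc5ccccc5)cc(OCc5ccccc5)c([Si](C)(C)C)c3[O-])[C@H]2OCc5ccccc5)cc1.[Li+] | intermediate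
40 | dimer with all-cis middle unit carrying the 4,6-bis(benzyloxy)-2-[(trifluoromethylsulfonyl)oxy]-3-(trimethylsilyl)phenyl group at C4 | c5ccccc5COc1ccc([C@H]2Oc3c(c(OCc5ccccc5)cc(OCc5ccccc5)c3[C@H]3c4c(OCc5ccccc5)cc(OCc5ccccc5)cc4O[C@@H](c4ccc(OCc5ccccc5)cc4)[C@H]3OCc5ccccc5)[C@@H](c3c(OCc5ccccc5)cc(OCc5ccccc5)c([Si](C)(C)C)c3OS(=O)(=O)C(F)(F)F)[C@H]2OCc5ccccc5)cc1 | intermediate
41 | aryne: dimer carrying the 4,6-bis(benzyloxy)-2,3-didehydrophenyl group at C4 of the middle unit (not isolated) | c5ccccc5COc1ccc([C@H]2Oc3c(c(OCc5ccccc5)cc(OCc5ccccc5)c3[C@H]3c4c(OCc5ccccc5)cc(OCc5ccccc5)cc4O[C@@H](c4ccc(OCc5ccccc5)cc4)[C@H]3OCc5ccccc5)[C@@H](C3=C(OCc5ccccc5)C=C(OCc5ccccc5)C#C3)[C@H]2OCc5ccccc5)cc1 | intermediate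
42 | dodeca-O-benzyl ether of 43 (all phenolic and all three 3-hydroxyls benzylated; 4-hydroxyl of the bottom unit free; bottom unit 2S,3S,4R) | c5ccccc5COc1ccc([C@H]2Oc3c(c(OCc5ccccc5)cc(OCc5ccccc5)c3[C@H]3c4c(OCc5ccccc5)cc(OCc5ccccc5)cc4O[C@@H](c4ccc(OCc5ccccc5)cc4)[C@H]3OCc5ccccc5)[C@@H](c3c(OCc5ccccc5)cc(OCc5ccccc5)c4c3O[C@@H](c3ccc(OCc5ccccc5)cc3)[C@@H](OCc5ccccc5)[C@@H]4O)[C@H]2OCc5ccccc5)cc1 | intermediate
43 | CNP0159291.1: (2S,3S,4R) all-cis top flavan-3-ol, 4→8 to (2R,3R,4S) all-cis middle flavan-3-ol, 4→8 to (2S,3S,4R) bottom flavan-3,4-diol; each unit 5,7-dihydroxy with a 4-hydroxyphenyl group at C2 | Oc1ccc([C@H]2Oc3c(c(O)cc(O)c3[C@H]3c4c(O)cc(O)cc4O[C@@H](c4ccc(O)cc4)[C@H]3O)[C@@H](c3c(O)cc(O)c4c3O[C@@H](c3ccc(O)cc3)[C@@H](O)[C@@H]4O)[C@H]2O)cc1 | target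

## Step count and risks

Total step count: 26. Longest linear sequence: 18 steps (steps 1–4, then 13–26).

Steps most likely to fail:

1. Step 25 (Proposed new method). What may go wrong: crowding at C8a beside the dimer slows alkoxide addition so that the aryne is consumed otherwise; the aryl anion is protonated instead of closing the ring; the unmasked β-alkoxy aldehyde fragments by retro-aldol; or facial selectivity at C4 is poor.
Fallback (sets out from 22 and 33, returns at 42, known chemistry only): ionic hydrogenation of 22 (Et3SiH, CF3CO2H, CH2Cl2, 0 °C) removes the benzylic hydroxyl and gives (2S,3S)-3,5,7-tris(benzyloxy)-2-[4-(benzyloxy)phenyl]chroman F5. NBS (CH2Cl2, −78 °C) brominates C8, the usual site for 5,7-dibenzyloxyflavans, to give the 8-bromochroman F6. Bromine–lithium exchange (n-BuLi, THF, −78 °C) and addition to ketone 33 give the trimeric tertiary carbinol F7. Bu3SnH/CF3CO2H reduces it, hydride again anti to the 3-benzyloxy group, to the all-cis protected trimer without the bottom 4-hydroxyl F8. DDQ in CH2Cl2/H2O then oxidises the only benzylic methylene (C4 of the bottom unit), and water adds anti to the axial 3-benzyloxy group to return 42 with the 3,4-trans hydroxyl.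

2. Step 19 (Proposed new method). What may go wrong: in the crowded setting beside the top unit, protonation of the aryl anion or retro-aldol loss of the unmasked alkoxide outruns ring closure.
Fallback (sets out from 30 and 11, returns at 32, known chemistry only): 30 and the free hydroxy Weinreb amide 11 are combined with CsF in MeCN at −20 °C, conditions under which arynes insert into alcohol O–H bonds. The alcohol is then never a free alkoxide, and the product is the aryl ether Weinreb amide F3, protonated at the former silyl carbon. i-Bu2AlH (THF, −78 °C) gives the aryl ether aldehyde F4. Me2AlCl (CH2Cl2, −78 °C) closes the ring by intramolecular Friedel–Crafts hydroxyalkylation at the only free position ortho to the ether oxygen and returns 32; either C4 epimer serves.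

3. Step 13 (Proposed new method). What may go wrong: the released alkoxide undergoes retro-aldol cleavage, or the aryl anion is quenched, before the aryne is trapped and cyclised.
Fallback (sets out from 18 and 5, returns at 22, known chemistry only): 18 and the free hydroxy Weinreb amide 5 with CsF in MeCN at −20 °C give, by aryne O–H insertion, the 3,5-bis(benzyloxy)phenyl ether Weinreb amide F1. i-Bu2AlH (THF, −78 °C) gives the aryl ether aldehyde F2. Me2AlCl (CH2Cl2, −78 °C) effects intramolecular Friedel–Crafts hydroxyalkylation ortho to the ether oxygen (both ortho positions are equivalent) and returns 22.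

## Further compounds

F1 | step 13 | (2R,3S)-2-(benzyloxy)-3-[4-(benzyloxy)phenyl]-3-[3,5-bis(benzyloxy)phenoxy]-N-methoxy-N-methylpropanamide | CON(C)C(=O)[C@H](OCc1ccccc1)[C@@H](Oc1cc(OCc2ccccc2)cc(OCc2ccccc2)c1)c1ccc(OCc2ccccc2)cc1
F2 | step 13 | (2R,3S)-2-(benzyloxy)-3-[4-(benzyloxy)phenyl]-3-[3,5-bis(benzyloxy)phenoxy]propanal | O=C[C@H](OCc1ccccc1)[C@@H](Oc1cc(OCc2ccccc2)cc(OCc2ccccc2)c1)c1ccc(OCc2ccccc2)cc1
F3 | step 19 | (2S,3R)-2-(benzyloxy)-3-[4-(benzyloxy)phenyl]-N-methoxy-N-methylpropanamide carrying at C3 the aryl ether oxygen of a 3,5-bis(benzyloxy)phenyl ring whose C2 bears the all-cis top unit (chroman-4-yl) | CON(C)C(=O)[C@@H](OCc5ccccc5)[C@H](Oc1cc(OCc5ccccc5)cc(OCc5ccccc5)c1[C@H]1c2c(OCc5ccccc5)cc(OCc5ccccc5)cc2O[C@@H](c2ccc(OCc5ccccc5)cc2)[C@H]1OCc5ccccc5)c1ccc(OCc5ccccc5)cc1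
F4 | step 19 | aldehyde corresponding to F3 (Weinreb amide replaced by formyl) | O=C[C@@H](OCc5ccccc5)[C@H](Oc1cc(OCc5ccccc5)cc(OCc5ccccc5)c1[C@H]1c2c(OCc5ccccc5)cc(OCc5ccccc5)cc2O[C@@H](c2ccc(OCc5ccccc5)cc2)[C@H]1OCc5ccccc5)c1ccc(OCc5ccccc5)cc1
F5 | step 25 | (2S,3S)-3,5,7-tris(benzyloxy)-2-[4-(benzyloxy)phenyl]chroman | c1c(OCc5ccccc5)cc(OCc5ccccc5)c2c1O[C@@H](c1ccc(OCc5ccccc5)cc1)[C@@H](OCc5ccccc5)C2
F6 | step 25 | (2S,3S)-3,5,7-tris(benzyloxy)-2-[4-(benzyloxy)phenyl]-8-bromochroman | Brc1c(OCc5ccccc5)cc(OCc5ccccc5)c2c1O[C@@H](c1ccc(OCc5ccccc5)cc1)[C@@H](OCc5ccccc5)C2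
F7 | step 25 | trimeric tertiary carbinol: 33 with C4 of the middle unit carrying OH and C8 of the bottom chroman F5 (aryl trans to 3-OBn) | c5ccccc5COc1ccc([C@H]2Oc3c(c(OCc5ccccc5)cc(OCc5ccccc5)c3[C@H]3c4c(OCc5ccccc5)cc(OCc5ccccc5)cc4O[C@@H](c4ccc(OCc5ccccc5)cc4)[C@H]3OCc5ccccc5)[C@](O)(c3c(OCc5ccccc5)cc(OCc5ccccc5)c4c3O[C@@H](c3ccc(OCc5ccccc5)cc3)[C@@H](OCc5ccccc5)C4)[C@H]2OCc5ccccc5)cc1
F8 | step 25 | dodeca-O-benzyl trimer lacking the bottom 4-hydroxyl (4-deoxy-42, all-cis top and middle units) | c5ccccc5COc1ccc([C@H]2Oc3c(c(OCc5ccccc5)cc(OCc5ccccc5)c3[C@H]3c4c(OCc5ccccc5)cc(OCc5ccccc5)cc4O[C@@H](c4ccc(OCc5ccccc5)cc4)[C@H]3OCc5ccccc5)[C@@H](c3c(OCc5ccccc5)cc(OCc5ccccc5)c4c3O[C@@H](c3ccc(OCc5ccccc5)cc3)[C@@H](OCc5ccccc5)C4)[C@H]2OCc5ccccc5)cc1
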